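1. The flask holds 0.10 M of starting material and 0.105 M of second substrate against 6.6 µM of free enzyme, so each enzyme has to turn over 15200 times to use up the starting material.

| setting | autumn | dawn | flask |
|---|---|---|---|
| starting material | 0.10 M | 0.20 M | 0.10 M |
| second substrate | 0.105 M | 0.105 M | 0.105 M |
| free enzyme | 6.6 µM | 6.6 µM | 6.6 µM |
| temperature | 25 °C | 31 °C | 25 °C |
| remark | the very flask that is asked about, followed so far | run made earlier |  |
| time |  |  | 6.0 d |

| autumn: time / h | autumn: target / % | dawn: time / h | dawn: target / % |
|---|---|---|---|
| 10.0 | 26.7 | 1.50 | 11.3 |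
| 30.0 | 25.8 | 3.00 | 11.2 |
| 60.0 | 25.1 | 5.00 | 12.3 |
| 96.0 | 25.0 | 6.00 | 12.0 |

(readings scatter by 0.5 percentage points)

- Wednesday's: at 6.0 d add free enzyme, 100 % of the amount charged, then wait 40 h
- Tuesday's: at 6.0 d raise the temperature by 25 K, then wait 40 h
- Saturday's: at 6.0 d add second substrate, 50.0 % of the amount charged, then wait 40 h
- Thursday's: at 6.0 d take out 90 % of the first product then present, then wait 40 h
- Sunday's: change nothing and wait 40 h more

* target, in percent of the starting material first charged, at 6.0 d
* what to do for the largest gain in target; "none" if nothing gains more than 2 percentage points (Wednesday's / Tuesday's / Saturday's / Thursday's / Sunday's / none)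
* target present, in percent of the starting material first charged, after Tuesday's
* target present, in percent of the starting material first charged, after Sunday's

- the volume of additions can be left aside

2. The first instants: I see none of them. The autumn flask already stands at 26.7 % after 10.0 h, and the warmer dawn flask at 11.3 % after 1.50 h, so in each the making lies before the first reading.

3. The middle: the autumn flask does not climb. I replace its curve by the mean of its readings, 25.6 %. That mean carries a scatter of 0.25 percentage points. The readings do fall by 1.7 points, and if that fall is real, the mean stands 0.65 points above the last reading. I accept that error.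

4. The stop: the mean means 0.0257 M of target. Taking one of each per target, the autumn flask keeps 0.0743 M of starting material and 0.0793 M of second substrate, so no charge has run out.

5. The dawn flask, with twice the starting material, reaches 0.0234 M of target, less than the autumn flask. Both flasks share the same enzyme charge. So I carry the turnover budget (total turnover number), the target made per enzyme charged: 3890 in the autumn flask, and 3550 in the dawn flask.

6. My reckoning for the autumn flask: with the budget used, it stays at 25.6 % through Sunday's and Tuesday's. Wednesday's buys a second budget, 26 points.

7. The forecast says 24.8 % now, 24.7 % after Sunday's, 23 % after Tuesday's, and Wednesday's as the best move, on the ground “so the enzyme has died”. Its figure for now stands below my mean, and so does its figure after Tuesday's, where I reckon no loss.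

8. The flask gives 26.0 % now, 26.0 % after Sunday's and 26.0 % after Tuesday's. The best move is Wednesday's, which gains 39 points.

    free enzyme → unfolded enzyme (k = 8.19 × 10⁻⁴ min⁻¹, Ea = 260 kJ mol⁻¹)
    starting material + free enzyme ⇌ first complex (K = 60.0 M⁻¹, k = 59500 M⁻¹ min⁻¹, Ea = 35.0 kJ mol⁻¹, ΔH = −30.0 kJ mol⁻¹)
    first complex → loaded enzyme + first product (k = 3920 min⁻¹, Ea = 70.0 kJ mol⁻¹)
    second substrate + loaded enzyme ⇌ second complex (K = 259 M⁻¹, k = 18200 M⁻¹ min⁻¹, Ea = 44.0 kJ mol⁻¹, ΔH = 5.00 kJ mol⁻¹)
    second complex ⇌ free enzyme + target (K = 0.270 M, k = 266 min⁻¹, Ea = 61.0 kJ mol⁻¹, ΔH = −28.0 kJ mol⁻¹)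
    target + free enzyme ⇌ isomer of the product + free enzyme, rate k6*[free enzyme]*[target] forward; the back reaction follows from the equilibrium constant (K = 5.54, k = 2310 M⁻¹ min⁻¹, Ea = 51.0 kJ mol⁻¹, ΔH = −5.00 kJ mol⁻¹)
    second substrate + second complex → spent catalyst (k = 0.726 M⁻¹ min⁻¹, Ea = 72.0 kJ mol⁻¹)
    (constants at 25 °C)

In the autumn flask at the start, second complex releases target at 266 min⁻¹ and leaves the working round with second substrate at 0.0762 min⁻¹, a ratio of 3491. The budget of that flask comes to 3939, with 99.9 % of the catalyst as spent catalyst after 144 h. Carried to the neighbour with 1.6 × 10⁻⁵ M of free enzyme, the budget of 3890 promises 62.2 % of the charge. That neighbour ends with 42.6 % target, 57.4 % isomer of the product and 0 % starting material.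

All runs were generated by integration with made-up constants; scatter was added.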